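The route rests on cutting the bond between C1′ of the veratryl ring and the benzylic CH2 (C7′) on lactone carbon C4. C7′ stands 1,3 to the lactone α-carbon C3. The two are therefore tied into a cyclopropane fused to the C3–C4 edge of the butanolide ring and activated by the C2 carbonyl plus a removable ester. This 3-oxabicyclo[3.1.0]hexan-2-one, made from (R)-epichlorohydrin, already carries C4. In one operation a 3,4-dimethoxyphenyl cuprate opens the three-membered ring at C7′, forming the aryl–CH2 bond, and the released C3 enolate is oxygenated. Decarboxylation, anti-selective benzylation of the α-hydroxy lactone dianion and hydrogenolysis complete (−)-trachelogenin.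

Key step: step 2

Remark: lactone atoms are labelled O1, C2 (C=O), C3, C4, C5 (OCH2). The C3 configuration of 8 and 9 is left open in name and SMILES, because both epimers give the same planar dianion 12.

Step 1
Reactants: 1 (R)-epichlorohydrin [(2R)-2-(chloromethyl)oxirane]; 2 dimethyl malonate
Product: 4 methyl (1S,5R)-2-oxo-3-oxabicyclo[3.1.0]hexane-1-carboxylate, via epoxy malonate 3 (not isolated)
Conditions: NaOMe (1.05 equiv), MeOH, 0 °C to reflux
Reagents that add atoms: none
Why: Malonate alkylation cascade: the malonate anion opens the epoxide of 1 at its CH2 terminus, the alkoxide displaces chloride to give epoxide 3 with the C–O bond of the stereocenter intact, and 3-exo-tet attack of the re-formed malonate anion with inversion at that carbon, followed by lactonisation of the cis ester, gives 4, so that C5 of 4 (the future C4) comes from the chiral pool and C1 follows from the cis ring fusion.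

Step 2
Reactants: 4 methyl (1S,5R)-2-oxo-3-oxabicyclo[3.1.0]hexane-1-carboxylate; 5 4-bromoveratrole (4-bromo-1,2-dimethoxybenzene)
Product: 8 methyl (4S)-4-(3,4-dimethoxybenzyl)-3-hydroxy-2-oxotetrahydrofuran-3-carboxylate (C3 open), via aryl Grignard reagent 6 (not isolated), via bromomagnesium enolate 7 (not isolated)
Conditions: 5, Mg, THF, 40 °C; CuI (0.2 equiv), −40 °C; 4, −40 to −20 °C; then 3-phenyl-2-(phenylsulfonyl)oxaziridine, −40 °C to rt; aq NH4Cl
Reagents that add atoms: 3-phenyl-2-(phenylsulfonyl)oxaziridine, O=S(=O)(c1ccccc1)N1OC1c1ccccc1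
Why: CuI and Grignard reagent 6 form a magnesium diarylcuprate of monovalent copper that attacks the cyclopropane CH2 (C6 of 4, the future C7′) in an SN2-like homoconjugate addition, the C1–C6 bond leaving as the chelated malonate-type enolate 7, and reductive elimination from the trivalent copper intermediate forges the aryl–CH2 bond. The closest known reaction type is the copper-catalysed ring opening of cyclopropane-1,1-dicarboxylates and of this bicyclic lactone class by Grignard reagents, followed by electrophilic enolate hydroxylation with an N-sulfonyloxaziridine (Davis oxidation). No ring is closed; the three-membered ring is opened while the butanolide ring persists. C5 of 4 is not touched and becomes C4 of 8 with unchanged geometry, and the new C3 center, expected to form by oxygen transfer anti to the C4 side chain, is erased again in step 5 and needs no control. The step needs attack at C6 rather than at C5 or at a carbonyl group: C6 is the only unsubstituted cyclopropane carbon, both acceptors sit on C1 with the lactone holding its carbonyl in overlap with the breaking bond, and the soft cuprate at low temperature prefers carbon–carbon cleavage to acyl addition. The position on the arene is fixed by the C–Br bond of 5, para to one methoxy group and meta to the other.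

Step 3
Reactants: 8 methyl (4S)-4-(3,4-dimethoxybenzyl)-3-hydroxy-2-oxotetrahydrofuran-3-carboxylate
Product: 9 (4S)-4-(3,4-dimethoxybenzyl)-3-hydroxydihydrofuran-2(3H)-one (C3 open)
Conditions: LiCl, H2O, DMSO, 135 °C, N2
Reagents that add atoms: none
Why: Krapcho dealkoxycarbonylation: chloride demethylates the ester by SN2, the carboxylate next to the lactone carbonyl loses CO2 and the resulting enediolate is protonated, while the non-acidic C4–H keeps its configuration.

Step 4
Reactants: 10 4-(benzyloxy)-3-methoxybenzyl alcohol
Product: 11 4-(benzyloxy)-3-methoxybenzyl bromide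
Conditions: PBr3, CH2Cl2, 0 °C; used without storage
Reagents that add atoms: phosphorus tribromide, BrP(Br)Br
Why: Bromination of an electron-rich benzylic alcohol through its phosphite ester and bromide displacement, with no stereocenter involved and the benzyl aryl ether inert.

Step 5
Reactants: 9 (4S)-4-(3,4-dimethoxybenzyl)-3-hydroxydihydrofuran-2(3H)-one; 11 4-(benzyloxy)-3-methoxybenzyl bromide
Product: 13 (3S,4S)-3-[4-(benzyloxy)-3-methoxybenzyl]-4-(3,4-dimethoxybenzyl)-3-hydroxydihydrofuran-2(3H)-one (O-benzyltrachelogenin), via dilithium enediolate 12 (not isolated)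
Conditions: LiN(iPr)2 (2.3 equiv), THF–DMPU, −78 °C; then 11, −78 to −20 °C; aq NH4Cl
Reagents that add atoms: none
Why: Alkylation of an α-hydroxy ester dianion: the enediolate reacts at its more nucleophilic carbon, and the bromide approaches the ring face opposite the C4 veratryl side chain, which sets C3 as S with the two benzyl groups trans and the hydroxyl group cis to C7′.

Step 6
Reactants: 13 O-benzyltrachelogenin
Product: 14 (−)-trachelogenin, (3S,4S)-4-(3,4-dimethoxybenzyl)-3-hydroxy-3-(4-hydroxy-3-methoxybenzyl)dihydrofuran-2(3H)-one
Conditions: H2 (1 atm), Pd/C (10 wt %), EtOAc–EtOH, rt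
Reagents that add atoms: none
Why: Catalytic hydrogenolysis cleaves only the benzyl aryl ether, since the tertiary alcohol is homobenzylic and the lactone, the methyl ethers and both stereocenters are untouched.

Compound list
1 | (R)-epichlorohydrin, (2R)-2-(chloromethyl)oxirane | ClC[C@H]1CO1 | starting material
2 | dimethyl malonate | COC(=O)CC(=O)OC | starting material
3 | dimethyl 2-{[(2R)-oxiran-2-yl]methyl}malonate | COC(=O)C(C[C@@H]1CO1)C(=O)OC | intermediate
4 | methyl (1S,5R)-2-oxo-3-oxabicyclo[3.1.0]hexane-1-carboxylate | COC(=O)[C@]12C[C@H]1COC2=O | intermediate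
5 | 4-bromoveratrole (4-bromo-1,2-dimethoxybenzene) | COc1ccc(Br)cc1OC | starting material
6 | 3,4-dimethoxyphenylmagnesium bromide | COc1ccc([Mg]Br)cc1OC | intermediate
7 | bromomagnesium enolate of methyl (4R)-4-(3,4-dimethoxybenzyl)-2-oxotetrahydrofuran-3-carboxylate | COC(=O)C1=C(O[Mg]Br)OC[C@@H]1Cc1ccc(OC)c(OC)c1 | intermediate
8 | methyl (4S)-4-(3,4-dimethoxybenzyl)-3-hydroxy-2-oxotetrahydrofuran-3-carboxylate (C3 open) | COC(=O)C1(O)C(=O)OC[C@@H]1Cc1ccc(OC)c(OC)c1 | intermediate
9 | (4S)-4-(3,4-dimethoxybenzyl)-3-hydroxydihydrofuran-2(3H)-one (C3 open) | OC1C(=O)OC[C@@H]1Cc1ccc(OC)c(OC)c1 | intermediate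
10 | 4-(benzyloxy)-3-methoxybenzyl alcohol | COc1cc(CO)ccc1OCc1ccccc1 | starting material
11 | 4-(benzyloxy)-3-methoxybenzyl bromide | COc1cc(CBr)ccc1OCc1ccccc1 | intermediate
12 | dilithium enediolate of 9, (4S)-configured | [Li]OC1=C(O[Li])OC[C@@H]1Cc1ccc(OC)c(OC)c1 | intermediate
13 | (3S,4S)-3-[4-(benzyloxy)-3-methoxybenzyl]-4-(3,4-dimethoxybenzyl)-3-hydroxydihydrofuran-2(3H)-one | COc1cc(C[C@@]2(O)C(=O)OC[C@@H]2Cc2ccc(OC)c(OC)c2)ccc1OCc1ccccc1 | intermediate
14 | (−)-trachelogenin | COc1cc(C[C@@]2(O)C(=O)OC[C@@H]2Cc2ccc(OC)c(OC)c2)ccc1O | target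

Total step count: 6. Longest linear sequence: 5 (steps 1, 2, 3, 5, 6).

Steps most likely to fail

1. Step 2.
- What may go wrong: the aryl metal may add to the ester or lactone carbonyl instead of the cyclopropane CH2. Oxygen transfer to the chelated, stabilised enolate may be slow while surplus aryl metal consumes the oxidant.
- Fallback, from 4 back to 9: the two events are separated, which also allows a large excess of cuprate. Ring opening of 4 with 6 and CuI alone, quenched with aqueous NH4Cl, should give methyl (4R)-4-(3,4-dimethoxybenzyl)-2-oxotetrahydrofuran-3-carboxylate F1. Krapcho dealkoxycarbonylation (LiCl, wet DMSO, heat) should give (4R)-4-(3,4-dimethoxybenzyl)dihydrofuran-2(3H)-one F2. Its far more nucleophilic lithium enolate (LiN(SiMe3)2, THF, −78 °C) is then hydroxylated with the same oxaziridine to reach 9.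

2. Step 5.
- What may go wrong: O-alkylation of the alkoxide, proton transfer that quenches the dianion, or insufficient facial selectivity.
- Fallback, from 9 back to 14: dianion 12 is added to commercial 4-(benzyloxy)-3-methoxybenzaldehyde. This aldol addition is faster than alkylation and cannot O-alkylate. It should give (3R,4S)-3-{[4-(benzyloxy)-3-methoxyphenyl](hydroxy)methyl}-4-(3,4-dimethoxybenzyl)-3-hydroxydihydrofuran-2(3H)-one F3 as a mixture at the carbinol carbon. Hydrogenolysis (H2, Pd/C, AcOH) then removes the electron-rich benzylic hydroxyl group and the benzyl ether together and arrives directly at 14.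

3. Step 3.
- What may go wrong: retro-Claisen cleavage, air oxidation of the enediolate, or chloride opening of the lactone at high temperature.
- Fallback, from 8 back to 9: nucleophilic dealkylation is replaced by hydrolysis. Saponification (LiOH, THF–H2O) and acidification, which re-closes the lactone, should give (4S)-4-(3,4-dimethoxybenzyl)-3-hydroxy-2-oxotetrahydrofuran-3-carboxylic acid F4. This acid is decarboxylated thermally in refluxing toluene through the cyclic hydrogen-bonded transition state of a β-carbonyl acid to give 9.

Further compounds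
F1 | step 2 | methyl (4R)-4-(3,4-dimethoxybenzyl)-2-oxotetrahydrofuran-3-carboxylate (C3 open) | COC(=O)C1C(=O)OC[C@@H]1Cc1ccc(OC)c(OC)c1
F2 | step 2 | (4R)-4-(3,4-dimethoxybenzyl)dihydrofuran-2(3H)-one | O=C1C[C@@H](Cc2ccc(OC)c(OC)c2)CO1
F3 | step 5 | (3R,4S)-3-{[4-(benzyloxy)-3-methoxyphenyl](hydroxy)methyl}-4-(3,4-dimethoxybenzyl)-3-hydroxydihydrofuran-2(3H)-one (carbinol carbon open) | COc1cc(C(O)[C@@]2(O)C(=O)OC[C@@H]2Cc2ccc(OC)c(OC)c2)ccc1OCc1ccccc1
F4 | step 3 | (4S)-4-(3,4-dimethoxybenzyl)-3-hydroxy-2-oxotetrahydrofuran-3-carboxylic acid (C3 open) | OC(=O)C1(O)C(=O)OC[C@@H]1Cc1ccc(OC)c(OC)c1
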